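**Assumption:** the target SMILES has no stereocentres (it is achiral), so "single enantiomer" does not apply and the route needs no stereocontrol. The only stereocentre in the route is the racemic carbinol in 10, which is destroyed in Step 6.

## Retrosynthetic overview

1. Target ⇐ bis-MOM isoflavone by global acetal removal (7-OH and 3'-OH unveiled last).
2. Bis-MOM isoflavone ⇐ o-hydroxyaryl enaminone (A ring) + 6-bromo-2,2-dimethylchromene (B/D rings). The C3–C1' bond and the pyranone C ring form in one operation (proposed new Pd-catalysed arylative annulation).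
3. Enaminone ⇐ 2',4'-dihydroxy-6'-methoxyacetophenone (4-O-MOM, then DMF-DMA).
4. Bromochromene ⇐ 5-bromo-o-vanillin: demethylation, 3-O-MOM, isobutenyl Grignard, o-quinone methide/oxa-6π ring closure.
5. Ring order: A and B rings are bought; the D (dimethylpyran) ring is formed first, the C (pyranone) ring last.

## Route

**Step 1**
Reactants: 1, 1-(2,4-dihydroxy-6-methoxyphenyl)ethan-1-one
Product: 3, 1-[2-hydroxy-6-methoxy-4-(methoxymethoxy)phenyl]ethan-1-one
Conditions: MOMCl (1.1 equiv), i-Pr2NEt, CH2Cl2, 0 °C → rt
Reagents that add atoms: 2, chloromethyl methyl ether (MOMCl), COCCl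
Why: Chemoselective O-alkylation (MOM protection); the 2-OH is locked in a hydrogen bond to the ketone, so only the free 4-OH reacts.

**Step 2**
Reactants: 3, 1-[2-hydroxy-6-methoxy-4-(methoxymethoxy)phenyl]ethan-1-one
Product: 5, (E)-3-(dimethylamino)-1-[2-hydroxy-6-methoxy-4-(methoxymethoxy)phenyl]prop-2-en-1-one
Conditions: DMF-DMA (2 equiv), PhMe, 95 °C
Reagents that add atoms: 4, N,N-dimethylformamide dimethyl acetal, COC(OC)N(C)C
Why: Standard enaminone formation by condensation of the methyl ketone with an amide acetal; it gives the E vinylogous amide, and MOM and OMe are inert.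

**Step 3**
Reactants: 6, 5-bromo-2-hydroxy-3-methoxybenzaldehyde
Product: 7, 5-bromo-2,3-dihydroxybenzaldehyde
Conditions: BBr3 (2.5 equiv), CH2Cl2, −78 °C → rt; H2O
Reagents that add atoms: none
Why: Lewis-acid cleavage of the aryl methyl ether (BBr3 demethylation); aldehyde and aryl bromide are tolerated.

**Step 4**
Reactants: 7, 5-bromo-2,3-dihydroxybenzaldehyde
Product: 8, 5-bromo-2-hydroxy-3-(methoxymethoxy)benzaldehyde
Conditions: NaH (2.2 equiv), DMF, 0 °C; MOMCl (1.0 equiv)
Reagents that add atoms: 2, chloromethyl methyl ether (MOMCl), COCCl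
Why: Dianion alkylation; the 3-phenoxide is not conjugated to the aldehyde and is the more nucleophilic oxygen, while the 2-phenoxide is stabilised by conjugation and chelation and is recovered as the free OH.

**Step 5**
Reactants: 8, 5-bromo-2-hydroxy-3-(methoxymethoxy)benzaldehyde
Product: 10, 4-bromo-2-(1-hydroxy-3-methylbut-2-en-1-yl)-6-(methoxymethoxy)phenol (racemic carbinol)
Conditions: 2-methyl-1-propenylmagnesium bromide (2.5 equiv), THF, 0 °C → rt; aq NH4Cl
Reagents that add atoms: 9, 2-methyl-1-propenylmagnesium bromide, CC(C)=C[Mg]Br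
Why: Grignard 1,2-addition to the salicylaldehyde (the first equivalent deprotonates the phenol); the aryl bromide and MOM ether do not react with an alkenyl Grignard at this temperature.

**Step 6**
Reactants: 10, 4-bromo-2-(1-hydroxy-3-methylbut-2-en-1-yl)-6-(methoxymethoxy)phenol
Product: 11, 6-bromo-8-(methoxymethoxy)-2,2-dimethyl-2H-chromene
Conditions: PPTS (5 mol %), PhMe, 4 Å MS, 80 °C
Reagents that add atoms: none
Why: Dehydration of the doubly activated (benzylic, allylic) carbinol gives an o-quinone methide that closes by oxa-6π electrocyclisation; only the 2-OH is ortho to the carbinol, so the ring oxygen is fixed unambiguously.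

**Step 7**
Reactants: 5, (E)-3-(dimethylamino)-1-[2-hydroxy-6-methoxy-4-(methoxymethoxy)phenyl]prop-2-en-1-one (1.2 equiv); 11, 6-bromo-8-(methoxymethoxy)-2,2-dimethyl-2H-chromene (1.0 equiv)
Product: 12, 5-methoxy-7-(methoxymethoxy)-3-[8-(methoxymethoxy)-2,2-dimethyl-2H-chromen-6-yl]-4H-chromen-4-one
Conditions: Pd2(dba)3 (2.5 mol %), XPhos (6 mol %), K3PO4 (3 equiv), PhMe, 100 °C, slow N2 sweep; then AcOH (5 equiv), 60 °C
Reagents that add atoms: none
Why: Proposed new method: a Pd-catalysed deaminative arylative annulation in which K3PO4 deprotonates the phenol of 5, the resulting phenoxide-enaminone (nucleophilic at Cα as a vinylogous amide, and in equilibrium by 6-endo oxa-Michael closure with the 2-(dimethylamino)chroman-4-one enolate) is captured at carbon by XPhos·Pd(Ar)Br from oxidative addition of 11, C–C reductive elimination from the C3-bound Pd enolate forms the C3–C1' bond, and E1cB loss of Me2NH (swept out by N2 to suppress C–N coupling, and completed by the AcOH quench) closes and aromatises the pyranone so that the aryl group ends at C3 and not C2; the closest known reaction types are Pd-catalysed ketone α-arylation with aryl bromides (Buchwald–Hartwig type) and the domino C–H functionalisation/annulation of o-hydroxyaryl enaminones with radical or onium arylating agents, and to my knowledge the Pd(0)/aryl bromide enolate-arylation manifold has not been shown for this annulation.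

**Step 8**
Reactants: 12, 5-methoxy-7-(methoxymethoxy)-3-[8-(methoxymethoxy)-2,2-dimethyl-2H-chromen-6-yl]-4H-chromen-4-one
Product: 13, Glycyrrhizaisoflavone B, 7-hydroxy-3-(8-hydroxy-2,2-dimethyl-2H-chromen-6-yl)-5-methoxy-4H-chromen-4-one
Conditions: 3 M aq HCl, MeOH/THF, 45 °C
Reagents that add atoms: none
Why: Acid-catalysed acetal hydrolysis removes both MOM ethers; the 5-OMe is not cleaved by protic acid, and 2,2-dimethylchromenes generally tolerate dilute HCl/MeOH.

## Compound list

1 | 1-(2,4-dihydroxy-6-methoxyphenyl)ethan-1-one (assumed commercial, CAS 3602-54-8) | CC(=O)c1c(O)cc(O)cc1OC | starting material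
2 | chloromethyl methyl ether (MOMCl) | COCCl | starting material (reagent)
3 | 1-[2-hydroxy-6-methoxy-4-(methoxymethoxy)phenyl]ethan-1-one | CC(=O)c1c(O)cc(OCOC)cc1OC | intermediate
4 | N,N-dimethylformamide dimethyl acetal | COC(OC)N(C)C | starting material (reagent)
5 | (E)-3-(dimethylamino)-1-[2-hydroxy-6-methoxy-4-(methoxymethoxy)phenyl]prop-2-en-1-one | CN(C)/C=C/C(=O)c1c(O)cc(OCOC)cc1OC | intermediate
6 | 5-bromo-2-hydroxy-3-methoxybenzaldehyde | COc1cc(Br)cc(C=O)c1O | starting material
7 | 5-bromo-2,3-dihydroxybenzaldehyde | O=Cc1cc(Br)cc(O)c1O | intermediate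
8 | 5-bromo-2-hydroxy-3-(methoxymethoxy)benzaldehyde | COCOc1cc(Br)cc(C=O)c1O | intermediate
9 | 2-methyl-1-propenylmagnesium bromide | CC(C)=C[Mg]Br | starting material (reagent)
10 | 4-bromo-2-(1-hydroxy-3-methylbut-2-en-1-yl)-6-(methoxymethoxy)phenol (racemic) | COCOc1cc(Br)cc(C(O)C=C(C)C)c1O | intermediate
11 | 6-bromo-8-(methoxymethoxy)-2,2-dimethyl-2H-chromene | COCOc1cc(Br)cc2C=CC(C)(C)Oc12 | intermediate
12 | 5-methoxy-7-(methoxymethoxy)-3-[8-(methoxymethoxy)-2,2-dimethyl-2H-chromen-6-yl]-4H-chromen-4-one | COc1cc(OCOC)cc2occ(-c3cc(OCOC)c4c(c3)C=CC(C)(C)O4)c(=O)c12 | intermediate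
13 | Glycyrrhizaisoflavone B | COc1cc(O)cc2occ(-c3cc(O)c4c(c3)C=CC(C)(C)O4)c(=O)c12 | target

## Summary

Total step count: 8 (convergent).
Longest linear sequence: 6 steps (6 → 7 → 8 → 10 → 11 → 12 → 13; Steps 3–8).

Three steps most likely to fail, each with a fallback:

1. **Step 7 (proposed new arylative annulation).** Risks are Heck-type C2 arylation, C–N coupling of released Me2NH, and O-arylation of the phenoxide. Known-chemistry fallback: cyclise 5 with I2 (CHCl3, rt) to 3-iodo-5-methoxy-7-(methoxymethoxy)chromone, convert 11 to its pinacol boronate (B2pin2, Pd(dppf)Cl2, KOAc), and join them by Suzuki–Miyaura coupling (Pd(dppf)Cl2, Na2CO3, DME/H2O) to reach the same 12.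

2. **Step 4 (selective 3-O-MOM of the catechol aldehyde).** Risk is a mixture of 2-O, 3-O and bis-MOM products. Fallback: skip the selective protection. Add the Grignard reagent (3.5 equiv) to unprotected 7 and cyclodehydrate to 6-bromo-2,2-dimethyl-2H-chromen-8-ol, where only the 2-OH can form the pyran. Then protect the single remaining phenol with MOMCl to reach 11.

3. **Step 8 (acidic MOM removal next to the acid-sensitive chromene).** Risk is hydration, methanol addition or dimerisation at the chromene double bond. Fallback: change the protecting-group strategy. Carry both phenols as TIPS ethers (TIPSCl in place of MOMCl in Steps 1 and 4) and finish with TBAF/AcOH in THF at 0 °C, so the phenols are released by fluoride and no acid is used.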